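The numbers stand for no real mixture; the flask was simulated.

In a closed, stirred vessel, a trace of free catalyst turned starting material and partner into target, while scavenger caught the released group.

    starting material + free catalyst → catalyst intermediate A (k1 = 600 M⁻¹ s⁻¹)
    partner + catalyst intermediate A → catalyst intermediate B (k2 = 9700 M⁻¹ s⁻¹)
    catalyst intermediate B → released group + catalyst intermediate C (k3 = 4100 s⁻¹)
    catalyst intermediate C → free catalyst + target (k4 = 2800 s⁻¹)
    partner + released group ⇌ idle adduct, settled at all times (K5 = 3.8 M⁻¹)
    scavenger + released group → scavenged by-product (k6 = 400 M⁻¹ s⁻¹)

starting material 39 mM; partner 78.0 mM; scavenger 39.0 mM; free catalyst 78 µM; time 80 s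

- for released group the idle adduct is counted in
- run time (flask): 80 s

- part of the starting material that has reacted at 80 s
- share of the unused partner that is free and not bound as idle adduct, at 80 s

I first asked where the catalyst sat. At the charges, the first step took up free catalyst at 23.4 s⁻¹. That was slower than the partner step at 757 s⁻¹, the release at 4100 s⁻¹ and the last step at 2800 s⁻¹. So I froze free catalyst at its charge and treated it as the resting state. The starting material then decayed as a pseudo-first-order species. I call its constant λ, the first rate constant times the charged catalyst, the catalyst clock:

λ = 0.0468 s⁻¹

λt = 3.74 at 80 s

part left = exp(−λt), so c = 97.6%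

Next came the released group, R. Against scavenger at its charge it lasted 0.0641 s, far shorter than the run, so I set its making equal to its removal. Scavenger and starting material were charged equally, and I let them fall together. Their ratio then cancelled:

R = λ/(scavenging constant) = 0.117 mM

bound over free partner = K·R, with K the balance constant of the adduct

fr = >99.9%

The forecast gave 97.5% and >99.9%, on the ground that “Step 1 dominates the resistance”. It took a small correction off the exponent, which I did not take.

The simulation gave 97.5% and >99.9%. In this flask, free catalyst stood at 96.6% at 8.00 s and 99.8% at 80.0 s, while the first step had half of its turnover up to 80 s behind it at 14.8 s; at 40.0 s starting material read 16.1% against 15.4% on the clock, and released group read 0.113 mM against my 0.117 mM. In the neighbour flask, charged with 9.8 mM of scavenger, λt was still 3.74 and 97.5% had reacted by 80 s, but by then scavenger had fallen to 0%, released group had risen to 24.8 mM, and the free share of unused partner was 91.4%.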